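**Retrosynthetic overview**
1. Target 17 ⇐ cross-conjugated dienone 16 by Os-catalysed syn-dihydroxylation of the exocyclic alkene, anti to the C4 acetate (sets C5 and C1').
2. 16 ⇐ acyclic (R,Z)-enynal 15 by Rh-catalysed formyl C–H activation and intramolecular alkyne hydroacylation (forms C1–C5 and the E-alkylidene).
3. 15 ⇐ tetradec-1-yne 7 + Z-enal 10 by catalytic asymmetric alkynylation with in-flask acetylation (sets C4), then direct oxidation of the primary silyl ether.
4. 7 ⇐ heptylmagnesium bromide 2 + heptynyl tosylate 4 (Cu-catalysed sp3–sp3 coupling); 10 ⇐ (Z)-but-2-ene-1,4-diol 8.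
5. Ring order: there is one ring, the cyclopentenone, closed in step 8.

Assumption: species bound to a catalytic metal inside a cycle (Cu, Zn–ligand, Rh, Os) are not numbered, and the (S,S)-ProPhenol written in step 6 stands for whichever ligand enantiomer gives the 4R carbinol (to be checked by Mosher ester on an aliquot taken before acylation).

**Step 1**
Reactants: 1 1-bromoheptane
Product: 2 heptylmagnesium bromide
Conditions: Mg turnings (1.1 equiv), I2 (cat.), THF, rt → reflux
Reagents that add atoms: magnesium [Mg]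
Why: Grignard formation by insertion of Mg into the primary C–Br bond; no stereocentre is involved.

**Step 2**
Reactants: 3 hept-6-yn-1-ol
Product: 4 hept-6-yn-1-yl 4-methylbenzenesulfonate
Conditions: TsCl (1.2 equiv), Et3N (1.5 equiv), DMAP (5 mol %), CH2Cl2, 0 °C → rt
Reagents that add atoms: p-toluenesulfonyl chloride Cc1ccc(cc1)S(=O)(=O)Cl
Why: O-sulfonylation (tosylation) of a primary alcohol; the terminal alkyne is untouched.

**Step 3**
Reactants: 2 heptylmagnesium bromide; 4 hept-6-yn-1-yl 4-methylbenzenesulfonate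
Product: 7 tetradec-1-yne, via tosyloxyheptynylmagnesium bromide 5 (not isolated), via tetradecynylmagnesium bromide 6 (not isolated)
Conditions: 2 (2.3 equiv), Li2CuCl4 (3 mol %), THF, −78 °C → rt; aq NH4Cl
Reagents that add atoms: none
Why: Kochi-type Cu-catalysed sp3–sp3 Grignard cross-coupling; the first equivalent of 2 only deprotonates the alkyne (5), the alkynyl group does not transfer from copper, and the heptyl cuprate displaces the primary tosylate to give 6, which is protonated on work-up.

**Step 4**
Reactants: 8 (Z)-but-2-ene-1,4-diol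
Product: 9 (Z)-4-(triethylsilyloxy)but-2-en-1-ol
Conditions: 8 (3 equiv), TESCl (1.0 equiv), imidazole (1.2 equiv), THF, 0 °C
Reagents that add atoms: chlorotriethylsilane CC[Si](Cl)(CC)CC
Why: statistical mono-silylation of a symmetrical diol used in excess (the excess is washed out with water); the Z-alkene comes from the starting material.

**Step 5**
Reactants: 9 (Z)-4-(triethylsilyloxy)but-2-en-1-ol
Product: 10 (Z)-4-(triethylsilyloxy)but-2-enal
Conditions: Dess–Martin periodinane (1.2 equiv), NaHCO3 (5 equiv), CH2Cl2, 0 °C; used at once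
Reagents that add atoms: none
Why: buffered Dess–Martin oxidation of a Z-allylic alcohol gives the Z-enal without amine or acid that would isomerise it, and the silyl ether survives.

**Step 6**
Reactants: 7 tetradec-1-yne; 10 (Z)-4-(triethylsilyloxy)but-2-enal
Product: 13 (R,Z)-1-(triethylsilyloxy)octadec-2-en-5-yn-4-yl acetate, via methyl(tetradecynyl)zinc 11 (not isolated), via methylzinc alkoxide 12 (not isolated)
Conditions: 7 (2.0 equiv, excess recovered), Me2Zn (2.0 equiv), (S,S)-ProPhenol (20 mol %), Ph3P=O (40 mol %), toluene, 0 °C; then 10 added slowly, 0–4 °C; then Ac2O (3 equiv), DMAP (10 mol %), 0 °C → rt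
Reagents that add atoms: acetic anhydride CC(=O)OC(C)=O; dimethylzinc C[Zn]C (its atoms stay only in 11 and 12)
Why: Zn–ProPhenol-catalysed asymmetric alkynylation of an enal, in which alkynylzinc 11 adds to one aldehyde face inside the chiral dinuclear zinc pocket and sets C4 as R, followed by O-acylation of zinc alkoxide 12 in the same flask.

**Step 7**
Reactants: 13 (R,Z)-1-(triethylsilyloxy)octadec-2-en-5-yn-4-yl acetate
Product: 15 (R,Z)-4-acetoxyoctadec-2-en-5-ynal, via alkoxydimethylsulfonium chloride 14 (not isolated)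
Conditions: (COCl)2 (3 equiv), DMSO (6 equiv), CH2Cl2, −78 °C; 13, −78 → −40 °C; Et3N (8 equiv), −78 → −20 °C; pH 7 buffer; used at once
Reagents that add atoms: dimethyl sulfoxide CS(C)=O and oxalyl chloride O=C(Cl)C(Cl)=O (atoms only in intermediate 14; none remain in 15)
Why: Swern oxidation applied directly to a primary triethylsilyl ether (Si-for-S exchange at the primary oxygen gives 14, then amine-induced fragmentation), which spares the secondary acetate and, kept cold, the Z-alkene and C4.

**Step 8**
Reactants: 15 (R,Z)-4-acetoxyoctadec-2-en-5-ynal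
Product: 16 (R,E)-4-oxo-5-tridecylidenecyclopent-2-en-1-yl acetate
Conditions: [Rh(cod)2]BF4 (10 mol %), rac-BINAP (10 mol %), pre-activated with H2 then degassed; CH2Cl2 (0.03 M), 25 °C, Ar, dark
Reagents that add atoms: none
Why: Proposed new method: cationic Rh(I)–bisphosphine adds oxidatively into the formyl C–H bond, and the tethered alkyne, held close by the Z-alkene, chelates the acyl-Rh(III) hydride and so disfavours decarbonylation; syn hydrorhodation (H to C6, Rh to C5) gives a six-membered acyl(alkenyl)rhodacycle, and C–C reductive elimination forms the C1–C5 ring bond. Because H and acyl arrive on the same side, the dodecyl chain ends cis to C4 (E), and C4 is not touched. The closest known reaction type is Rh(I)-catalysed intramolecular alkyne hydroacylation of saturated 4- and 5-alkynals (to cyclopentenones and (E)-2-alkylidenecyclopentanones); it has not been shown for a (Z)-2-en-5-ynal with a propargylic acyloxy stereocentre giving a 5-alkylidenecyclopent-2-enone.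

**Step 9**
Reactants: 16 (R,E)-4-oxo-5-tridecylidenecyclopent-2-en-1-yl acetate
Product: 17 (1R,5S)-5-hydroxy-5-[(S)-1-hydroxytridecyl]-4-oxocyclopent-2-en-1-yl acetate
Conditions: OsO4 (3 mol %), NMO (1.5 equiv), citric acid (1 equiv), t-BuOH/H2O 1:1, 0 °C → rt
Reagents that add atoms: osmium tetroxide O=[Os](=O)(=O)=O (delivers both oxygens); N-methylmorpholine N-oxide C[N+]1([O-])CCOCC1 and water O (net oxygen and hydrogen sources in turnover)
Why: Os-catalysed syn-dihydroxylation (Upjohn type, citric-acid-buffered for electron-poor alkenes and to prevent acetyl migration); the trisubstituted exocyclic alkene reacts before the ring cis-disubstituted enone alkene, and addition to the face anti to the C4 acetate of the E-alkene gives 5S and 1'S together.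

**Compound list**
1 | 1-bromoheptane | CCCCCCCBr | starting material
2 | heptylmagnesium bromide | CCCCCCC[Mg]Br | intermediate
3 | hept-6-yn-1-ol | C#CCCCCCO | starting material
4 | hept-6-yn-1-yl 4-methylbenzenesulfonate | C#CCCCCCOS(=O)(=O)c1ccc(C)cc1 | intermediate
5 | [7-(tosyloxy)hept-1-yn-1-yl]magnesium bromide (not isolated) | Br[Mg]C#CCCCCCOS(=O)(=O)c1ccc(C)cc1 | intermediate
6 | (tetradec-1-yn-1-yl)magnesium bromide (not isolated) | Br[Mg]C#CCCCCCCCCCCCC | intermediate
7 | tetradec-1-yne | C#CCCCCCCCCCCCC | intermediate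
8 | (Z)-but-2-ene-1,4-diol | OC/C=C\CO | starting material
9 | (Z)-4-(triethylsilyloxy)but-2-en-1-ol | OC/C=C\CO[Si](CC)(CC)CC | intermediate
10 | (Z)-4-(triethylsilyloxy)but-2-enal | O=C/C=C\CO[Si](CC)(CC)CC | intermediate
11 | methyl(tetradec-1-yn-1-yl)zinc (not isolated) | C[Zn]C#CCCCCCCCCCCCC | intermediate
12 | methylzinc (R,Z)-1-(triethylsilyloxy)octadec-2-en-5-yn-4-olate (not isolated) | C[Zn]O[C@H](/C=C\CO[Si](CC)(CC)CC)C#CCCCCCCCCCCCC | intermediate
13 | (R,Z)-1-(triethylsilyloxy)octadec-2-en-5-yn-4-yl acetate | CC[Si](CC)(CC)OC/C=C\[C@@H](OC(C)=O)C#CCCCCCCCCCCCC | intermediate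
14 | {[(R,Z)-4-acetoxyoctadec-2-en-5-yn-1-yl]oxy}dimethylsulfonium chloride (not isolated) | C[S+](C)OC/C=C\[C@@H](OC(C)=O)C#CCCCCCCCCCCCC.[Cl-] | intermediate
15 | (R,Z)-4-acetoxyoctadec-2-en-5-ynal | O=C/C=C\[C@@H](OC(C)=O)C#CCCCCCCCCCCCC | intermediate
16 | (R,E)-4-oxo-5-tridecylidenecyclopent-2-en-1-yl acetate | O=C1C=C[C@@H](OC(C)=O)/C1=C\CCCCCCCCCCCC | intermediate
17 | (1R,5S)-5-hydroxy-5-[(S)-1-hydroxytridecyl]-4-oxocyclopent-2-en-1-yl acetate | CCCCCCCCCCCC[C@H](O)[C@@]1(O)C(=O)C=C[C@H]1OC(C)=O | target

**Totals**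
Total step count: 9.
Longest linear sequence: 6 steps (for example 1 → 2 → 7 → 13 → 15 → 16 → 17, steps 1, 3, 6, 7, 8, 9; the branches from 3 and from 8 are also 6).

**Three steps most likely to fail**

Step 8 (the new reaction). The risks are decarbonylation of the acyl-rhodium hydride, Z-to-E isomerisation of 15 (the E-enal cannot close), a Rh-induced 1,3-acyloxy shift of the propargylic acetate, and 6-endo closure. The fallback is the known aldol-condensation route to the same dienone; it sets out from 2 and comes back at 16. Grignard 2 (2.2 equiv) is coupled with commercial 6-bromohexan-1-ol (OCCCCCCBr) under Li2CuCl4 catalysis to give tridecan-1-ol F1. F1 is oxidised (TEMPO, PhI(OAc)2, CH2Cl2) to tridecanal F2. Commercial (S)-4-hydroxycyclopent-2-en-1-one (O=C1C=C[C@@H](O)C1) is silylated (TBSCl, imidazole, DMF) to (S)-4-(tert-butyldimethylsilyloxy)cyclopent-2-en-1-one F3. Its kinetic lithium enolate (LDA, THF, −78 °C) adds to F2 anti to the silyloxy group to give (4R,5S)-4-(tert-butyldimethylsilyloxy)-5-(1-hydroxytridecyl)cyclopent-2-en-1-one F4 (both carbinol epimers are used). Mesylation and elimination (MsCl, Et3N; then DBU) give (R,E)-4-(tert-butyldimethylsilyloxy)-5-tridecylidenecyclopent-2-en-1-one F5. Desilylation (HF·pyridine, THF) gives (R,E)-4-hydroxy-5-tridecylidenecyclopent-2-en-1-one F6, and acetylation (Ac2O, pyridine, DMAP) gives 16.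

Step 7. The risks are Z-to-E isomerisation or loss of acetic acid under the amine base, and incomplete silicon-to-sulfur exchange. The fallback sets out from 13 and comes back at 15. The silyl ether is first cleaved with HF·pyridine (THF/pyridine, 0 °C) to (R,Z)-1-hydroxyoctadec-2-en-5-yn-4-yl acetate F7. F7 is then oxidised without any amine (TEMPO cat., PhI(OAc)2, CH2Cl2, 0 °C) to 15.

Step 6. The risks are modest ee or Z/E erosion with a Z-enal, and incomplete acylation in the flask. The fallback sets out from 7 and 10 and comes back at 13. Alkyne 7 is lithiated (n-BuLi, THF, −78 °C) and added to 10 to give racemic (Z)-1-(triethylsilyloxy)octadec-2-en-5-yn-4-ol F8. F8 is oxidised (Dess–Martin periodinane, NaHCO3) to (Z)-1-(triethylsilyloxy)octadec-2-en-5-yn-4-one F9. CBS reduction with (R)-Me-CBS and catecholborane (toluene, −78 °C), the alkynyl group acting as the small and the alkenyl as the large substituent, gives (R,Z)-1-(triethylsilyloxy)octadec-2-en-5-yn-4-ol F10. Acetylation (Ac2O, pyridine, DMAP) gives 13.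

**Further compounds**
F1 | step 8 | tridecan-1-ol | CCCCCCCCCCCCCO
F2 | step 8 | tridecanal | CCCCCCCCCCCCC=O
F3 | step 8 | (S)-4-(tert-butyldimethylsilyloxy)cyclopent-2-en-1-one | O=C1C=C[C@@H](O[Si](C)(C)C(C)(C)C)C1
F4 | step 8 | (4R,5S)-4-(tert-butyldimethylsilyloxy)-5-(1-hydroxytridecyl)cyclopent-2-en-1-one | O=C1C=C[C@@H](O[Si](C)(C)C(C)(C)C)[C@@H]1C(O)CCCCCCCCCCCC
F5 | step 8 | (R,E)-4-(tert-butyldimethylsilyloxy)-5-tridecylidenecyclopent-2-en-1-one | O=C1C=C[C@@H](O[Si](C)(C)C(C)(C)C)/C1=C\CCCCCCCCCCCC
F6 | step 8 | (R,E)-4-hydroxy-5-tridecylidenecyclopent-2-en-1-one | O=C1C=C[C@@H](O)/C1=C\CCCCCCCCCCCC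
F7 | step 7 | (R,Z)-1-hydroxyoctadec-2-en-5-yn-4-yl acetate | OC/C=C\[C@@H](OC(C)=O)C#CCCCCCCCCCCCC
F8 | step 6 | rac-(Z)-1-(triethylsilyloxy)octadec-2-en-5-yn-4-ol | CC[Si](CC)(CC)OC/C=C\C(O)C#CCCCCCCCCCCCC
F9 | step 6 | (Z)-1-(triethylsilyloxy)octadec-2-en-5-yn-4-one | CC[Si](CC)(CC)OC/C=C\C(=O)C#CCCCCCCCCCCCC
F10 | step 6 | (R,Z)-1-(triethylsilyloxy)octadec-2-en-5-yn-4-ol | CC[Si](CC)(CC)OC/C=C\[C@@H](O)C#CCCCCCCCCCCCC
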